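**Retrosynthetic overview**
- Gardenin D ⇐ chelation-directed 5-O-demethylation and 3'-O-debenzylation of 3'-benzyloxy-5,6,7,8,4'-pentamethoxyflavone.
- Ring C (the pyranone) is formed last, by oxidative cyclisation of a 2'-hydroxychalcone; rings A and B are elaborated from bought benzene rings.
- The chalcone Cα–Cβ bond ⇐ intermolecular Claisen–Schmidt aldol condensation of 2'-hydroxy-3',4',5',6'-tetramethoxyacetophenone (ring A) with O-benzylisovanillin (ring B).
- Ring A ketone ⇐ C-acetylation of 2,3,4,5-tetramethoxyphenol ⇐ 2,3,4-trimethoxybenzaldehyde (Dakin, methylation, formylation, Dakin); ring B aldehyde ⇐ isovanillin + benzyl bromide.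

Assumption: Gardenin D has no stereocentre and no stereogenic double bond, so the SMILES defines one achiral compound; the racemic non-isolated intermediates 14 and 16 lose their stereocentre before the target.

**Step 1**
Reactants: 1 2,3,4-trimethoxybenzaldehyde
Product: 3 2,3,4-trimethoxyphenol, via 2,3,4-trimethoxyphenyl formate 2 (not isolated)
Conditions: mCPBA (1.3 equiv), CH2Cl2, 0 °C to rt, 12 h; then KOH, MeOH/H2O, rt, 1 h; aq HCl work-up
Reagents that add atoms: meta-chloroperoxybenzoic acid (mCPBA), O=C(OO)c1cccc(Cl)c1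
Why: Baeyer–Villiger (Dakin-type) oxidation, in which the ortho/para-methoxy groups make the aryl group migrate to give the aryl formate, which is saponified in the same pot.

**Step 2**
Reactants: 3 2,3,4-trimethoxyphenol
Product: 4 1,2,3,4-tetramethoxybenzene
Conditions: MeI (1.5 equiv), K2CO3 (2 equiv), acetone, reflux, 6 h
Reagents that add atoms: iodomethane, CI
Why: Williamson ether synthesis (SN2 O-methylation of the phenoxide), with no competing nucleophilic site.

**Step 3**
Reactants: 4 1,2,3,4-tetramethoxybenzene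
Product: 6 2,3,4,5-tetramethoxybenzaldehyde, via α-chloro ether 5 (not isolated)
Conditions: Cl2CHOMe (1.2 equiv), TiCl4 (2 equiv), CH2Cl2, −10 to 0 °C, 1 h; then ice/1 M HCl
Reagents that add atoms: dichloromethyl methyl ether, COC(Cl)Cl; water, O
Why: Rieche formylation (Friedel–Crafts alkylation, then hydrolysis); the two free ring positions are symmetry-equivalent and activated by an ortho and a para OMe, and the aldehyde formed deactivates the ring against a second formylation.

**Step 4**
Reactants: 6 2,3,4,5-tetramethoxybenzaldehyde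
Product: 8 2,3,4,5-tetramethoxyphenol, via 2,3,4,5-tetramethoxyphenyl formate 7 (not isolated)
Conditions: mCPBA (1.2 equiv), CH2Cl2, 0 °C to rt, 8 h; then KOH, degassed MeOH/H2O, 0 °C, 30 min, N2; aq HCl work-up; used directly
Reagents that add atoms: meta-chloroperoxybenzoic acid (mCPBA), O=C(OO)c1cccc(Cl)c1
Why: Baeyer–Villiger (Dakin-type) oxidation with aryl migration favoured by the ortho and para OMe groups; the formate shields the oxidation-prone phenol until mild saponification under N2.

**Step 5**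
Reactants: 8 2,3,4,5-tetramethoxyphenol
Product: 11 1-(2-hydroxy-3,4,5,6-tetramethoxyphenyl)ethanone, via 2,3,4,5-tetramethoxyphenyl acetate 9 (not isolated), via difluoroboron chelate 10 (not isolated)
Conditions: AcOH (solvent), BF3·OEt2 (3 equiv), 90 °C, 3 h; then H2O/EtOH, 60 °C, 30 min
Reagents that add atoms: acetic acid, CC(=O)O
Why: BF3-mediated O-acetylation and Fries rearrangement place the acetyl group on the only free ring carbon, ortho to OH; the ketone is held as its BF2 chelate, which blocks further reaction and is hydrolysed on work-up.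

**Step 6**
Reactants: 12 isovanillin (3-hydroxy-4-methoxybenzaldehyde)
Product: 13 3-(benzyloxy)-4-methoxybenzaldehyde
Conditions: BnBr (1.1 equiv), K2CO3 (1.5 equiv), DMF, 60 °C, 3 h
Reagents that add atoms: benzyl bromide, BrCc1ccccc1
Why: Williamson O-benzylation masks the ring B phenol so that it cannot deactivate the aldehyde as a phenoxide in the aldol step.

**Step 7**
Reactants: 11 1-(2-hydroxy-3,4,5,6-tetramethoxyphenyl)ethanone; 13 3-(benzyloxy)-4-methoxybenzaldehyde (1.15 equiv)
Product: 15 (E)-3-[3-(benzyloxy)-4-methoxyphenyl]-1-(2-hydroxy-3,4,5,6-tetramethoxyphenyl)prop-2-en-1-one, via β-hydroxy ketone aldol adduct 14 (not isolated)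
Conditions: 50% aq KOH (8 equiv), EtOH, rt, 48 h; then ice/2 M HCl
Reagents that add atoms: none
Why: Claisen–Schmidt (crossed aldol) condensation of the methyl ketone enolate with a non-enolisable aldehyde, followed by E1cB dehydration to the thermodynamically favoured E-enone, so the carbinol stereocentre of 14 is lost.

**Step 8**
Reactants: 15 the (E)-chalcone
Product: 17 2-[3-(benzyloxy)-4-methoxyphenyl]-5,6,7,8-tetramethoxy-4H-chromen-4-one, via racemic flavanone 16 (not isolated)
Conditions: I2 (0.1 equiv), DMSO, 130 °C, 3 h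
Reagents that add atoms: none
Why: Oxidative cyclisation in which intramolecular oxa-Michael addition of the 2'-OH closes ring C and I2 dehydrogenates the flavanone to the flavone, with DMSO regenerating I2 from HI.

**Step 9**
Reactants: 17 the 3'-O-benzyl flavone
Product: 18 2-(3-hydroxy-4-methoxyphenyl)-5,6,7,8-tetramethoxy-4H-chromen-4-one
Conditions: H2 (1 atm), 10% Pd/C, EtOAc/MeOH 1:1, rt, 4 h
Reagents that add atoms: none
Why: Catalytic hydrogenolysis cleaves only the benzylic C–O bond; the methyl ethers and the conjugated pyranone C2=C3 bond are inert at 1 atm.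

**Step 10**
Reactants: 18 the 3'-hydroxy pentamethoxyflavone
Product: 20 Gardenin D (5-hydroxy-2-(3-hydroxy-4-methoxyphenyl)-6,7,8-trimethoxy-4H-chromen-4-one), via bis(dichloroboryl) ether 19 (not isolated)
Conditions: BCl3 (1 M in CH2Cl2, 3.5 equiv), CH2Cl2, −20 to 0 °C, 2 h; then H2O/1 M HCl, rt, 30 min
Reagents that add atoms: none
Why: Chelation-controlled Lewis-acid ether cleavage, in which boron bound to the C4 carbonyl activates only the peri 5-OMe for chloride attack while non-chelated methyl ethers are inert to BCl3 at 0 °C; the transient 3'-O–BCl2 is hydrolysed on work-up.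

**Compound list**
1 | 2,3,4-trimethoxybenzaldehyde | COc1ccc(C=O)c(OC)c1OC | starting material
2 | 2,3,4-trimethoxyphenyl formate | COc1ccc(OC=O)c(OC)c1OC | intermediate
3 | 2,3,4-trimethoxyphenol | COc1ccc(O)c(OC)c1OC | intermediate
4 | 1,2,3,4-tetramethoxybenzene | COc1ccc(OC)c(OC)c1OC | intermediate
5 | 1-[chloro(methoxy)methyl]-2,3,4,5-tetramethoxybenzene (α-chloro ether, racemic) | COC(Cl)c1cc(OC)c(OC)c(OC)c1OC | intermediate
6 | 2,3,4,5-tetramethoxybenzaldehyde | COc1cc(C=O)c(OC)c(OC)c1OC | intermediate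
7 | 2,3,4,5-tetramethoxyphenyl formate | COc1cc(OC=O)c(OC)c(OC)c1OC | intermediate
8 | 2,3,4,5-tetramethoxyphenol | COc1cc(O)c(OC)c(OC)c1OC | intermediate
9 | 2,3,4,5-tetramethoxyphenyl acetate | COc1cc(OC(C)=O)c(OC)c(OC)c1OC | intermediate
10 | difluoroboron chelate of 11 (BF2 bridging the phenolate O and the ketone O) | CC1=[O+][B-](F)(F)Oc2c(OC)c(OC)c(OC)c(OC)c12 | intermediate
11 | 1-(2-hydroxy-3,4,5,6-tetramethoxyphenyl)ethanone | CC(=O)c1c(O)c(OC)c(OC)c(OC)c1OC | intermediate
12 | isovanillin (3-hydroxy-4-methoxybenzaldehyde) | COc1ccc(C=O)cc1O | starting material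
13 | 3-(benzyloxy)-4-methoxybenzaldehyde | COc1ccc(C=O)cc1OCc1ccccc1 | intermediate
14 | 3-[3-(benzyloxy)-4-methoxyphenyl]-3-hydroxy-1-(2-hydroxy-3,4,5,6-tetramethoxyphenyl)propan-1-one (racemic) | COc1ccc(C(O)CC(=O)c2c(O)c(OC)c(OC)c(OC)c2OC)cc1OCc1ccccc1 | intermediate
15 | (E)-3-[3-(benzyloxy)-4-methoxyphenyl]-1-(2-hydroxy-3,4,5,6-tetramethoxyphenyl)prop-2-en-1-one | COc1ccc(/C=C/C(=O)c2c(O)c(OC)c(OC)c(OC)c2OC)cc1OCc1ccccc1 | intermediate
16 | 2-[3-(benzyloxy)-4-methoxyphenyl]-5,6,7,8-tetramethoxychroman-4-one (racemic flavanone) | COc1ccc(C2CC(=O)c3c(OC)c(OC)c(OC)c(OC)c3O2)cc1OCc1ccccc1 | intermediate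
17 | 2-[3-(benzyloxy)-4-methoxyphenyl]-5,6,7,8-tetramethoxy-4H-chromen-4-one | COc1ccc(-c2cc(=O)c3c(OC)c(OC)c(OC)c(OC)c3o2)cc1OCc1ccccc1 | intermediate
18 | 2-(3-hydroxy-4-methoxyphenyl)-5,6,7,8-tetramethoxy-4H-chromen-4-one | COc1ccc(-c2cc(=O)c3c(OC)c(OC)c(OC)c(OC)c3o2)cc1O | intermediate
19 | 5,3'-bis(dichloroboryloxy)-6,7,8,4'-tetramethoxyflavone (5-O–B chelated to C4=O) | COc1ccc(-c2cc(=O)c3c(OB(Cl)Cl)c(OC)c(OC)c(OC)c3o2)cc1OB(Cl)Cl | intermediate
20 | Gardenin D (5,3'-dihydroxy-6,7,8,4'-tetramethoxyflavone) | COc1ccc(-c2cc(=O)c3c(O)c(OC)c(OC)c(OC)c3o2)cc1O | target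

**Totals**
Total step count: 10. Longest linear sequence: 9 steps (1 → 20 through steps 1–5 and 7–10); step 6 is the one-step side branch.

**Three steps most likely to fail**

Step 5 (C-acetylation of the very electron-rich, oxidation-prone phenol 8; possible quinone formation, BF3-induced demethylation or a stalled Fries step). The fallback sets out from 8, replaces the electrophilic acylation by directed ortho-metalation, and comes back at 11. Phenol 8 is protected with chloromethyl methyl ether and i-Pr2NEt in CH2Cl2 to give 1,2,3,4-tetramethoxy-5-(methoxymethoxy)benzene F1. sec-BuLi/TMEDA in THF at −78 °C removes the single ring proton, which is flanked by OMOM and OMe. N-Methoxy-N-methylacetamide traps the aryllithium as the lithium N-methoxy-N-methyl hemiaminal alkoxide F2, which collapses on aqueous NH4Cl quench to 1-[2,3,4,5-tetramethoxy-6-(methoxymethoxy)phenyl]ethanone F3. HCl in MeOH at 50 °C then removes the MOM group to give 11.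

Step 7 (aldol of a ketone flanked by two ortho substituents and carrying a phenoxide; slow enolisation, incomplete conversion, Cannizzaro loss of 13). The fallback sets out from 13, uses 11 as the enolate partner, forms the same C–C bond by an intermolecular Claisen-type enolate acylation, and comes back at 17, bypassing chalcone 15. Aldehyde 13 is oxidised (NaClO2, NaH2PO4, 2-methyl-2-butene, t-BuOH/H2O) to 3-(benzyloxy)-4-methoxybenzoic acid F4, which is converted with (COCl)2 and catalytic DMF in CH2Cl2 into 3-(benzyloxy)-4-methoxybenzoyl chloride F5. Ketone 11 is doubly deprotonated with LiN(SiMe3)2 (3.2 equiv) in THF at −78 °C and C-acylated by F5 to give 1-[3-(benzyloxy)-4-methoxyphenyl]-3-(2-hydroxy-3,4,5,6-tetramethoxyphenyl)propane-1,3-dione F6. Catalytic H2SO4 in AcOH at 90 °C for 1 h closes ring C through 2-[3-(benzyloxy)-4-methoxyphenyl]-2-hydroxy-5,6,7,8-tetramethoxychroman-4-one F7, which dehydrates to 17.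

Step 10 (selectivity of the demethylation: over-cleavage at 6-OMe, or at 4'-OMe next to the borylated 3'-oxygen). The fallback sets out from 17 and comes back at 20, reversing the order of the endgame so that the Lewis acid never meets the free ring B phenol. Flavone 17 is treated with anhydrous AlCl3 (5 equiv) in MeCN at rt to 40 °C. The acetonitrile-moderated Lewis acid cleaves only the chelated 5-OMe, giving the 5-O-dichloroaluminium chelate of the 3'-benzyloxy flavone F8. Warm dilute HCl releases 3'-(benzyloxy)-5-hydroxy-6,7,8,4'-tetramethoxyflavone F9. Hydrogenolysis (H2, 10% Pd/C, EtOAc/MeOH) of the benzyl ether then gives 20.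

**Further compounds**
F1 | step 5 | 1,2,3,4-tetramethoxy-5-(methoxymethoxy)benzene | COCOc1cc(OC)c(OC)c(OC)c1OC
F2 | step 5 | lithium 1-[methoxy(methyl)amino]-1-[2,3,4,5-tetramethoxy-6-(methoxymethoxy)phenyl]ethoxide (racemic tetrahedral adduct) | CON(C)C(C)(O[Li])c1c(OCOC)c(OC)c(OC)c(OC)c1OC
F3 | step 5 | 1-[2,3,4,5-tetramethoxy-6-(methoxymethoxy)phenyl]ethanone | CC(=O)c1c(OCOC)c(OC)c(OC)c(OC)c1OC
F4 | step 7 | 3-(benzyloxy)-4-methoxybenzoic acid | COc1ccc(C(=O)O)cc1OCc1ccccc1
F5 | step 7 | 3-(benzyloxy)-4-methoxybenzoyl chloride | COc1ccc(C(Cl)=O)cc1OCc1ccccc1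
F6 | step 7 | 1-[3-(benzyloxy)-4-methoxyphenyl]-3-(2-hydroxy-3,4,5,6-tetramethoxyphenyl)propane-1,3-dione | COc1ccc(C(=O)CC(=O)c2c(O)c(OC)c(OC)c(OC)c2OC)cc1OCc1ccccc1
F7 | step 7 | 2-[3-(benzyloxy)-4-methoxyphenyl]-2-hydroxy-5,6,7,8-tetramethoxychroman-4-one (racemic hemiketal) | COc1ccc(C2(O)CC(=O)c3c(OC)c(OC)c(OC)c(OC)c3O2)cc1OCc1ccccc1
F8 | step 10 | 5-O-dichloroaluminium chelate of 3'-(benzyloxy)-6,7,8,4'-tetramethoxyflavone | COc1ccc(-c2cc(=O)c3c(O[Al](Cl)Cl)c(OC)c(OC)c(OC)c3o2)cc1OCc1ccccc1
F9 | step 10 | 3'-(benzyloxy)-5-hydroxy-6,7,8,4'-tetramethoxyflavone | COc1ccc(-c2cc(=O)c3c(O)c(OC)c(OC)c(OC)c3o2)cc1OCc1ccccc1
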